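**Retrosynthetic overview** (cembrane numbering)
1. The 14-membered carbocycle is closed last, by ring-closing metathesis at the E C6=C7 alkene of an unprotected triol-butenolide diene.
2. Key bond C10-C11: the β-carbon of an α-alkylidene δ-lactone is released from its (Z)-enol triflate by NiCl2/CrCl2 as a β-acylvinyl anion (an sp2 homoenolate). It attacks the C10 aldehyde, and the new alkoxide switches the six-membered lactone to the butenolide and frees the C1 hydroxyl.
3. West half (C11-C14, C1-C6, C20): C1 comes from Sharpless epoxidation of 2-isopropylallyl alcohol. Radical chain extension gives the δ-lactone, a Wittig reaction gives the E C2=C3 enone, silver-catalysed asymmetric allylation sets C4, and formylation/triflation follows.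
4. East half (C7-C10): C8 comes from Sharpless epoxidation of commercial (Z)-3-methylpent-2-en-4-yn-1-ol, followed by one-pot hydride opening/alkyne reduction and oxidation.
5. Ring order: δ-lactone (temporary, step 4), butenolide (step 12), macrocycle (step 13).

Assumption: C1 is the carbinol carbon bearing isopropyl and C20 the lactone carbonyl; the facial sense of the two ligand-controlled additions (steps 6 and 12) is carried over from the closest known methyl ketones and aldehydes.

**Step 1**
Reactants: 1 prop-2-yn-1-ol (propargyl alcohol); 2 isopropylmagnesium chloride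
Product: 3 3-methyl-2-methylidenebutan-1-ol (2-isopropylallyl alcohol)
Conditions: iPrMgCl (2.5 equiv), CuI (10 mol %), THF, -10 °C to rt; H2O
Reagents that add atoms: none
Why: Copper-catalysed carbomagnesiation of the magnesium alkoxide of propargyl alcohol (Duboudin-Jousseaume reaction) places isopropyl on the inner alkyne carbon through a five-membered chelate, and protonation gives the 2-substituted allyl alcohol with no stereocentre formed.

**Step 2**
Reactants: 3 3-methyl-2-methylidenebutan-1-ol
Product: 4 [(2S)-2-(propan-2-yl)oxiran-2-yl]methanol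
Conditions: Ti(OiPr)4 (5 mol %), L-(+)-DIPT (6 mol %), t-BuOOH, 4 Å MS, CH2Cl2, -20 °C
Reagents that add atoms: tert-butyl hydroperoxide, CC(C)(C)OO
Why: In the Sharpless asymmetric epoxidation L-(+)-tartrate oxidises 2-substituted allyl alcohols on the face that gives the (S)-glycidol (as with methallyl alcohol), and this C-O bond becomes the C1 carbinol centre (1S) of the target.

**Step 3**
Reactants: 4 [(2S)-2-(propan-2-yl)oxiran-2-yl]methanol
Product: 5 (2S)-2-(iodomethyl)-3-methylbutane-1,2-diol
Conditions: LiI, AcOH, THF, rt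
Reagents that add atoms: lithium iodide, [Li+].[I-]
Why: Acid-assisted SN2 halohydrin formation opens the 2,2-disubstituted epoxide at its unhindered CH2, so the C-O bond at the quaternary centre is untouched and its configuration is kept.

**Step 4**
Reactants: 5 (2S)-2-(iodomethyl)-3-methylbutane-1,2-diol; 6 methyl acrylate
Product: 8 (6S)-6-(hydroxymethyl)-6-(propan-2-yl)oxan-2-one, via hydroxy ester 7 (not isolated)
Conditions: methyl acrylate (8 equiv), Bu3SnH (syringe pump), AIBN (cat.), PhMe, 85 °C; then PPTS (cat.), 85 °C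
Reagents that add atoms: none
Why: In a Giese radical conjugate addition the primary β-hydroxyalkyl radical (which does not fragment) adds to the acrylate terminus to build C14-C13-C12-C20, and acid-catalysed lactonisation through the tertiary hydroxyl gives the favoured six-membered lactone without touching the stereocentre.

**Step 5**
Reactants: 8 (6S)-6-(hydroxymethyl)-6-(propan-2-yl)oxan-2-one; 9 1-(triphenylphosphoranylidene)propan-2-one
Product: 11 (6S)-6-[(1E)-3-oxobut-1-en-1-yl]-6-(propan-2-yl)oxan-2-one, via lactone aldehyde 10 (not isolated)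
Conditions: Dess-Martin periodinane, CH2Cl2, rt; then Ph3P=CHCOMe, 40 °C
Reagents that add atoms: none
Why: Dess-Martin oxidation followed in the same flask by Wittig olefination with a stabilised ylide gives the E enone (C2=C3), and the aldehyde has no α-hydrogen so C1 cannot epimerise.

**Step 6**
Reactants: 11 (6S)-6-[(1E)-3-oxobut-1-en-1-yl]-6-(propan-2-yl)oxan-2-one; 12 allyltrimethoxysilane
Product: 13 (6S)-6-[(1E,3R)-3-hydroxy-3-methylhexa-1,5-dien-1-yl]-6-(propan-2-yl)oxan-2-one
Conditions: AgF (5 mol %), (R)-DIFLUORPHOS (5 mol %), MeOH (1 equiv), THF, -78 to -40 °C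
Reagents that add atoms: none
Why: The silver-catalysed asymmetric Sakurai-Hosomi allylation of ketones adds only 1,2 to conjugated methyl ketones, and the chiral silver-allyl species attacks the Re face of the ketone under catalyst control to set C4 as R, the remote C1 centre having no say.

**Step 7**
Reactants: 13 (6S)-6-[(1E,3R)-3-hydroxy-3-methylhexa-1,5-dien-1-yl]-6-(propan-2-yl)oxan-2-one
Product: 14 (3Z,6S)-3-(hydroxymethylidene)-6-[(1E,3R)-3-hydroxy-3-methylhexa-1,5-dien-1-yl]-6-(propan-2-yl)oxan-2-one (enol of the 3-formyl lactone)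
Conditions: LiN(iPr)2 (2.2 equiv), THF, -78 °C; HCO2Et; AcOH
Reagents that add atoms: ethyl formate, CCOC=O
Why: Crossed Claisen condensation (α-formylation) occurs at the only enolisable site, is run cold so the allyl-ester enolate has no time for an Ireland-Claisen shift, and leaves the product as its stabilised enolate until the quench, touching no stereocentre.

**Step 8**
Reactants: 14 enol of the 3-formyl lactone
Product: 15 [(Z)-{(6S)-6-[(1E,3R)-3-hydroxy-3-methylhexa-1,5-dien-1-yl]-2-oxo-6-(propan-2-yl)oxan-3-ylidene}methyl] trifluoromethanesulfonate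
Conditions: LiN(SiMe3)2 (1.05 equiv), THF, -78 °C; Comins' reagent, to 0 °C
Reagents that add atoms: N-(5-chloropyridin-2-yl)bis(trifluoromethanesulfonimide) (Comins' reagent), O=S(=O)(N(c1ccc(Cl)cn1)S(=O)(=O)C(F)(F)F)C(F)(F)F
Why: O-Sulfonylation of the lithium chelate (enolate oxygen and lactone carbonyl on one lithium, U-shape) places OTf cis to the carbonyl as in lithium-directed Z-selective triflation of 1,3-dicarbonyl compounds, while the neutral tertiary alcohol does not react with the N-aryl triflimide.

**Step 9**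
Reactants: 16 (2Z)-3-methylpent-2-en-4-yn-1-ol
Product: 17 [(2S,3R)-3-ethynyl-3-methyloxiran-2-yl]methanol
Conditions: Ti(OiPr)4 (5 mol %), L-(+)-DIPT (6 mol %), t-BuOOH, 4 Å MS, CH2Cl2, -20 °C
Reagents that add atoms: tert-butyl hydroperoxide, CC(C)(C)OO
Why: Sharpless asymmetric epoxidation with L-(+)-tartrate attacks the same face as in nerol (giving 2S,3R), which fixes the quaternary C-O centre that becomes C8, and the alkyne is inert.

**Step 10**
Reactants: 17 [(2S,3R)-3-ethynyl-3-methyloxiran-2-yl]methanol
Product: 18 (3S)-3-methylpent-4-ene-1,3-diol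
Conditions: NaAlH2(OCH2CH2OMe)2 (4 equiv), THF, 0 °C, then 45 °C; H2O
Reagents that add atoms: none
Why: Hydroxyl-directed hydride opening of the 2,3-epoxy alcohol at C2 gives the 1,3-diol, and the propargylic alkoxide so formed directs hydroalumination of the alkyne to the vinyl group, the C8-O bond staying intact (3S).

**Step 11**
Reactants: 18 (3S)-3-methylpent-4-ene-1,3-diol
Product: 19 (3S)-3-hydroxy-3-methylpent-4-enal
Conditions: TEMPO (10 mol %), PhI(OAc)2, CH2Cl2, 0 °C to rt; used at once
Reagents that add atoms: none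
Why: Oxoammonium (TEMPO) oxidation takes the primary alcohol to the aldehyde under near-neutral conditions, the tertiary alcohol cannot be oxidised, and retro-aldol cleavage is avoided by immediate use.

**Step 12**
Reactants: 15 (Z)-enol triflate of the west half; 19 (3S)-3-hydroxy-3-methylpent-4-enal
Product: 21 (5R)-5-[(2S)-2-hydroxy-2-methylbut-3-en-1-yl]-3-[(3S,4E,6R)-3,6-dihydroxy-6-methyl-3-(propan-2-yl)nona-4,8-dien-1-yl]furan-2(5H)-one, via hydroxy alkylidene lactone 20 (not isolated)
Conditions: CrCl2 (4 equiv), (S)-N-[2-(4-isopropyl-4,5-dihydrooxazol-2-yl)-6-methylphenyl]methanesulfonamide (4.4 equiv), Et3N (4.4 equiv), NiCl2 (2 mol %), THF, rt, 16 h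
Reagents that add atoms: none
Why: Proposed new method: zerovalent nickel inserts into the C-OTf bond and passes the alkenyl group to chromium with retention, so the β-carbon of the unsaturated lactone, normally an acceptor, attacks the equally electrophilic aldehyde carbon as a β-acylvinyl anion in a Nozaki-Hiyama-Kishi reaction, the chiral sulfonamide on trivalent chromium directs attack to the Si face (10R), and the alkoxide held cis to the lactone carbonyl transacylates to the less strained conjugated five-membered lactone and releases the C1 alkoxide; the closest known reactions are Ni/Cr couplings of alkenyl triflates, couplings of (Z)-3-iodoacrylates with aldehydes that give butenolides directly, and sulfonamide-controlled asymmetric Ni/Cr couplings.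

**Step 13**
Reactants: 21 triol-butenolide diene
Product: 22 (1S,2E,4R,6E,8S,10R)-1,4,8-trihydroxycembra-2,6,11-trien-20,10-olide (CHEBI:68873)
Conditions: second-generation Hoveyda-Grubbs catalyst, (H2IMes)Cl2Ru(=CH-2-iPrOC6H4) (10 mol %), 1,4-benzoquinone (20 mol %), PhMe (1 mM), 80 °C
Reagents that add atoms: none
Why: Ring-closing metathesis joins the only two terminal alkenes (homoallylic C6 and the C7 vinyl carbinol), the C2=C3 alkene between two quaternary carbons and the butenolide alkene being inert, and the quaternary allylic C8 forces the E geometry while no stereocentre is touched.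

**Compound list**
1 | prop-2-yn-1-ol | C#CCO | starting material
2 | isopropylmagnesium chloride | CC(C)[Mg]Cl | starting material
3 | 3-methyl-2-methylidenebutan-1-ol | C=C(CO)C(C)C | intermediate
4 | [(2S)-2-(propan-2-yl)oxiran-2-yl]methanol | OC[C@@]1(C(C)C)CO1 | intermediate
5 | (2S)-2-(iodomethyl)-3-methylbutane-1,2-diol | OC[C@@](O)(C(C)C)CI | intermediate
6 | methyl acrylate | C=CC(=O)OC | starting material
7 | methyl (5S)-5-hydroxy-5-(hydroxymethyl)-6-methylheptanoate | OC[C@@](O)(C(C)C)CCCC(=O)OC | intermediate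
8 | (6S)-6-(hydroxymethyl)-6-(propan-2-yl)oxan-2-one | OC[C@@]1(C(C)C)CCCC(=O)O1 | intermediate
9 | 1-(triphenylphosphoranylidene)propan-2-one | CC(=O)C=P(c1ccccc1)(c1ccccc1)c1ccccc1 | starting material
10 | (2S)-6-oxo-2-(propan-2-yl)oxane-2-carbaldehyde | O=C[C@@]1(C(C)C)CCCC(=O)O1 | intermediate
11 | (6S)-6-[(1E)-3-oxobut-1-en-1-yl]-6-(propan-2-yl)oxan-2-one | CC(=O)/C=C/[C@@]1(C(C)C)CCCC(=O)O1 | intermediate
12 | allyltrimethoxysilane | C=CC[Si](OC)(OC)OC | starting material
13 | (6S)-6-[(1E,3R)-3-hydroxy-3-methylhexa-1,5-dien-1-yl]-6-(propan-2-yl)oxan-2-one | C=CC[C@@](C)(O)/C=C/[C@@]1(C(C)C)CCCC(=O)O1 | intermediate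
14 | (3Z,6S)-3-(hydroxymethylidene)-6-[(1E,3R)-3-hydroxy-3-methylhexa-1,5-dien-1-yl]-6-(propan-2-yl)oxan-2-one | C=CC[C@@](C)(O)/C=C/[C@@]1(C(C)C)CC/C(=C/O)C(=O)O1 | intermediate
15 | [(Z)-{(6S)-6-[(1E,3R)-3-hydroxy-3-methylhexa-1,5-dien-1-yl]-2-oxo-6-(propan-2-yl)oxan-3-ylidene}methyl] trifluoromethanesulfonate | C=CC[C@@](C)(O)/C=C/[C@@]1(C(C)C)CC/C(=C/OS(=O)(=O)C(F)(F)F)C(=O)O1 | intermediate
16 | (2Z)-3-methylpent-2-en-4-yn-1-ol | OC/C=C(/C)C#C | starting material
17 | [(2S,3R)-3-ethynyl-3-methyloxiran-2-yl]methanol | OC[C@@H]1O[C@]1(C)C#C | intermediate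
18 | (3S)-3-methylpent-4-ene-1,3-diol | C=C[C@@](C)(O)CCO | intermediate
19 | (3S)-3-hydroxy-3-methylpent-4-enal | C=C[C@@](C)(O)CC=O | intermediate
20 | (3Z,6S)-3-[(2R,4S)-2,4-dihydroxy-4-methylhex-5-en-1-ylidene]-6-[(1E,3R)-3-hydroxy-3-methylhexa-1,5-dien-1-yl]-6-(propan-2-yl)oxan-2-one | C=CC[C@@](C)(O)/C=C/[C@@]1(C(C)C)CC/C(=C/[C@H](O)C[C@](C)(O)C=C)C(=O)O1 | intermediate
21 | (5R)-5-[(2S)-2-hydroxy-2-methylbut-3-en-1-yl]-3-[(3S,4E,6R)-3,6-dihydroxy-6-methyl-3-(propan-2-yl)nona-4,8-dien-1-yl]furan-2(5H)-one | C=CC[C@@](C)(O)/C=C/[C@@](O)(C(C)C)CCC1=C[C@@H](C[C@](C)(O)C=C)OC1=O | intermediate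
22 | (1S,2E,4R,6E,8S,10R)-1,4,8-trihydroxycembra-2,6,11-trien-20,10-olide | CC(C)[C@]1(O)/C=C/[C@](C)(O)C/C=C/[C@@](C)(O)C[C@@H]2C=C(CC1)C(=O)O2 | target

**Step count**
Total step count: 13. Longest linear sequence: 10 (steps 1-8, 12, 13). The east half (steps 9-11) runs in parallel.

**Steps most likely to fail**

Step 12. An enol triflate of a formyl lactone is an untested Ni/Cr partner. Aldehyde 19 can undergo retro-aldol cleavage on Lewis-acidic chromium. Ligand control next to a free tertiary alkoxide is uncertain, and any E triflate gives an adduct that cannot switch rings.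

The fallback moves the reversed polarity to the other partner. It sets out from 19 and 15 and comes back at 20 and hence 21.
- Aldehyde 19 reacts with propane-1,3-dithiol and MgBr2·OEt2 to give the dithiane carbinol F1.
- The dianion of this dithiane (n-BuLi, 2 equiv, THF/HMPA), an acyl anion equivalent for C10, displaces triflate from the lithium alkoxide of 15 by conjugate addition-elimination and gives the dithianyl alkylidene lactone F2.
- MeI/CaCO3 in aqueous MeCN unmasks the (Z)-ene-keto lactone F3.
- (S)-Me-CBS oxazaborolidine with catecholborane reduces the ketone, with the alkenyl group acting as the large group, to the 10R alcohol 20, which switches rings to 21.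

Step 13. Closing a 14-membered ring onto a vinyl carbinol may stall, oligomerise or give E/Z mixtures.

The fallback closes the ring at C10-C11 instead. It sets out from 15 and 18 and comes back at 22.
- Cross-metathesis of 15 with excess 18 (same ruthenium catalyst) gives the E diol enol triflate F4.
- TEMPO/PhI(OAc)2 then gives the seco aldehyde F5.
- High-dilution CrCl2/NiCl2 coupling with the same sulfonamide closes the carbocycle to the bridged macrocyclic hydroxy lactone F6, whose ring switch delivers 22 directly.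

Step 4. Direct reduction of the iodide, acrylate telomers and slow lactonisation can erode the yield.

The fallback replaces the radical step by ionic and catalytic steps. It sets out from 4 and comes back at 8.
- Vinylmagnesium bromide/CuI opens the epoxide at CH2 to give the homoallylic diol F7.
- Cross-metathesis with methyl acrylate gives the enoate diol F8.
- Hydrogenation (H2, Pd/C) gives 7, which lactonises with PPTS to 8.

**Further compounds**
F1 | step 12 | (2S)-1-(1,3-dithian-2-yl)-2-methylbut-3-en-2-ol | C=C[C@@](C)(O)CC1SCCCS1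
F2 | step 12 | (3Z,6S)-3-({2-[(2S)-2-hydroxy-2-methylbut-3-en-1-yl]-1,3-dithian-2-yl}methylidene)-6-[(1E,3R)-3-hydroxy-3-methylhexa-1,5-dien-1-yl]-6-(propan-2-yl)oxan-2-one | C=CC[C@@](C)(O)/C=C/[C@@]1(C(C)C)CC/C(=C/C2(C[C@](C)(O)C=C)SCCCS2)C(=O)O1
F3 | step 12 | (3Z,6S)-3-[(4S)-4-hydroxy-4-methyl-2-oxohex-5-en-1-ylidene]-6-[(1E,3R)-3-hydroxy-3-methylhexa-1,5-dien-1-yl]-6-(propan-2-yl)oxan-2-one | C=CC[C@@](C)(O)/C=C/[C@@]1(C(C)C)CC/C(=C/C(=O)C[C@](C)(O)C=C)C(=O)O1
F4 | step 13 | [(Z)-{(6S)-2-oxo-6-(propan-2-yl)-6-[(1E,3R,5E,7S)-3,7,9-trihydroxy-3,7-dimethylnona-1,5-dien-1-yl]oxan-3-ylidene}methyl] trifluoromethanesulfonate | OCC[C@](C)(O)/C=C/C[C@@](C)(O)/C=C/[C@@]1(C(C)C)CC/C(=C/OS(=O)(=O)C(F)(F)F)C(=O)O1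
F5 | step 13 | [(Z)-{(6S)-6-[(1E,3R,5E,7S)-3,7-dihydroxy-3,7-dimethyl-9-oxonona-1,5-dien-1-yl]-2-oxo-6-(propan-2-yl)oxan-3-ylidene}methyl] trifluoromethanesulfonate | O=CC[C@](C)(O)/C=C/C[C@@](C)(O)/C=C/[C@@]1(C(C)C)CC/C(=C/OS(=O)(=O)C(F)(F)F)C(=O)O1
F6 | step 13 | bridged macrocyclic hydroxy lactone (C10-C11 closed, 10R, C1-O-C20 six-membered lactone still in place) | C1[C@](C)(O)/C=C/C[C@@](C)(O)/C=C/[C@@]2(C(C)C)CC/C(=C/[C@@H]1O)C(=O)O2
F7 | step 4 | (2S)-2-(propan-2-yl)pent-4-ene-1,2-diol | OC[C@@](O)(C(C)C)CC=C
F8 | step 4 | methyl (2E,5S)-5-hydroxy-5-(hydroxymethyl)-6-methylhept-2-enoate | OC[C@@](O)(C(C)C)C/C=C/C(=O)OC
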